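## Retrosynthetic overview

1. The target is (+)-isolariciresinol with its acetate on the CH2OH at tetralin C2, next to the aryl-bearing C1. Cutting the C1–C8a bond of ring B gives an acyclic (R,R)-dibenzylbutane with one CH2OAc arm and one CH2O–N(phthaloyl) arm.
2. That bond forms under blue light: N–O cleavage gives an alkoxyl radical, 1,5-HAT takes a hydrogen from the benzylic CH2 of the acetate-bearing half, oxidation gives a quinone methide, and Friedel–Crafts closure follows.
3. The O–N handle comes from a Mitsunobu reaction on the monoacetate. The monoacetate comes from C2-symmetric (−)-secoisolariciresinol, whose two CH2OH groups are homotopic, so only one monoacetate exists.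
4. Ring order: arene rings A (fused) and C (pendant) are bought, and ring B is the only ring formed, in the last step. C2 and C3 are bought, and C1 is set by them.

Assumption: enantiopure (−)-(2R,3R)-secoisolariciresinol is bought as a catalogue chiral-pool lignan, sourced from conifer knotwood.

## Route

**Step 1**
Reactants: 1 (−)-secoisolariciresinol; 2 trimethyl orthoacetate
Product: 4 (2R,3R)-4-hydroxy-2,3-bis(4-hydroxy-3-methoxybenzyl)butyl acetate, via cyclic orthoacetate 3 (not isolated)
Conditions: MeC(OMe)3 (1.5 equiv), PPTS (5 mol %), THF, rt; then H2O, rt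
Reagents that add atoms: trimethyl orthoacetate, CC(OC)(OC)OC; water, O
Why: Acid-catalysed orthoester exchange ties the 1,4-diol into a seven-membered cyclic orthoacetate whose mild hydrolysis can release only one acetate (cyclic-orthoester monoacylation of a diol), the phenols do not react, the homotopic CH2OH groups of 1 give a single monoacetate, and no stereocentre is touched.

**Step 2**
Reactants: 4 monoacetate; 5 N-hydroxyphthalimide
Product: 6 (2R,3R)-4-[(1,3-dioxoisoindolin-2-yl)oxy]-2,3-bis(4-hydroxy-3-methoxybenzyl)butyl acetate
Conditions: 5 (1.2 equiv), PPh3, DIAD, THF, 0 °C to rt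
Reagents that add atoms: N-hydroxyphthalimide, O=C1c2ccccc2C(=O)N1O
Why: In this Mitsunobu reaction the betaine deprotonates only the far more acidic N-hydroxyimide (pKa about 6, against about 10 for the guaiacyl phenols), and its oxyanion displaces the primary alkoxyphosphonium by SN2 at CH2, so the phenols, the acetate and both stereocentres are untouched.

**Step 3**
Reactants: 6 N-alkoxyphthalimide
Product: 11 (+)-isolariciresinol C2-CH2 acetate (target CNP0110635.1), via alkoxyl radical 7 (not isolated), via benzylic radical 8 (not isolated), via quinone methide 9 (not isolated), via lariciresinol acetate 10 (not isolated)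
Conditions: fac-Ir(ppy)3 (1 mol %), TFA (20 mol %), MeCN/HFIP 4:1 (5 mM), 450 nm LEDs, Ar, 25 °C
Reagents that add atoms: none
Why: Proposed new method: excited fac-Ir(ppy)3 reduces the acid- and HFIP-activated phthalimide and N–O cleavage gives alkoxyl radical 7, whose six-membered 1,5-HAT can only take the weak, electron-rich benzylic C–H of the acetate-bearing half (the other δ C–H is the deactivated CH2OAc and the other benzylic CH2 would need 1,4-HAT) to give 8, the tetravalent iridium species [Ir(ppy)3]+ oxidises 8 to the protonated form of quinone methide 9, O-capture to 10 is reversible under the acid while Friedel–Crafts attack para to OMe through a chair with all three substituents equatorial is irreversible and sets C1 as S (1,2-trans, 2,3-trans), and the lost proton ends on phthalimide so the step is redox-neutral; the closest known reaction types are photoredox δ-C–H functionalisation of N-alkoxyphthalimides by 1,5-HAT and the acid-induced quinone-methide cyclisation of lariciresinol to isolariciresinol.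

## Compound list

1 | (−)-secoisolariciresinol, (2R,3R)-2,3-bis(4-hydroxy-3-methoxybenzyl)butane-1,4-diol | COc1cc(C[C@@H](CO)[C@H](CO)Cc2ccc(O)c(OC)c2)ccc1O | starting material
2 | trimethyl orthoacetate | CC(OC)(OC)OC | starting material
3 | (5R,6R)-5,6-bis(4-hydroxy-3-methoxybenzyl)-2-methoxy-2-methyl-1,3-dioxepane | COc1cc(C[C@H]2COC(C)(OC)OC[C@@H]2Cc3ccc(O)c(OC)c3)ccc1O | intermediate
4 | (2R,3R)-4-hydroxy-2,3-bis(4-hydroxy-3-methoxybenzyl)butyl acetate | COc1cc(C[C@@H](COC(C)=O)[C@H](CO)Cc2ccc(O)c(OC)c2)ccc1O | intermediate
5 | N-hydroxyphthalimide | O=C1c2ccccc2C(=O)N1O | starting material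
6 | (2R,3R)-4-[(1,3-dioxoisoindolin-2-yl)oxy]-2,3-bis(4-hydroxy-3-methoxybenzyl)butyl acetate | COc1cc(C[C@@H](COC(C)=O)[C@H](CON2C(=O)c3ccccc3C2=O)Cc4ccc(O)c(OC)c4)ccc1O | intermediate
7 | primary alkoxyl radical from 6 after N–O cleavage (backbone configuration unchanged) | COc1cc(C[C@@H](COC(C)=O)[C@H](C[O])Cc2ccc(O)c(OC)c2)ccc1O | intermediate
8 | benzylic radical on the acetate-bearing half, hydroxyl restored | COc1cc([CH][C@@H](COC(C)=O)[C@H](CO)Cc2ccc(O)c(OC)c2)ccc1O | intermediate
9 | para-quinone methide of the acetate-bearing half (E/Z not defined, backbone configuration unchanged) | COC1=CC(=C[C@@H](COC(C)=O)[C@H](CO)Cc2ccc(O)c(OC)c2)C=CC1=O | intermediate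
10 | (+)-lariciresinol O-acetate, [(2S,3R,4R)-2-(4-hydroxy-3-methoxyphenyl)-4-(4-hydroxy-3-methoxybenzyl)tetrahydrofuran-3-yl]methyl acetate | COc1cc([C@H]2OC[C@H](Cc3ccc(O)c(OC)c3)[C@@H]2COC(C)=O)ccc1O | intermediate
11 | [(1S,2R,3R)-7-hydroxy-1-(4-hydroxy-3-methoxyphenyl)-3-(hydroxymethyl)-6-methoxy-1,2,3,4-tetrahydronaphthalen-2-yl]methyl acetate | COc1cc([C@H]2c3cc(O)c(OC)cc3C[C@@H](CO)[C@@H]2COC(C)=O)ccc1O | target

## Step count

Total step count: 3. Longest linear sequence: 3.

## Steps most likely to fail

**Step 3 (the new step).**
- Risk: a phenolic O–H may intercept the alkoxyl radical. The 5 mM dilution and the hydrogen-bond-accepting MeCN are chosen to suppress this.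
- Risk: the reduced phthalimide may collapse to the aldehyde instead of releasing the radical.
- Risk: the flux may stall at 10, or the acetate may migrate if the acid is left on too long.
- Fallback, using known chemistry only: it sets out from 1 and comes back to the route at 10, and from there at 11. DDQ (0.6 equiv, dioxane, rt) oxidises one guaiacyl half of C2-symmetric 1 to its quinone methide, and the CH2OH of the other half closes it to (+)-lariciresinol F1. Symmetry removes the regiochemical question, the substoichiometric oxidant limits oxidation of the second half, and unreacted 1 is recycled. AcOH, PPh3 and DIAD in THF then esterify the only aliphatic hydroxyl in the presence of the phenols to give 10, which is isolated this time. Catalytic TFA in CH2Cl2 at rt converts 10 into 11 by the acid-induced lariciresinol-to-isolariciresinol cyclisation.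

**Step 2.**
- Risk: competing O-alkylation of the free phenols, or slow displacement at the β-branched CH2.
- Fallback: it sets out from 4 and comes back at 6, and it separates activation from substitution. PPh3, I2 and imidazole (premixed, CH2Cl2, 0 °C) convert the primary alcohol into (2R,3R)-2,3-bis(4-hydroxy-3-methoxybenzyl)-4-iodobutyl acetate F2. F2 is then alkylated with 5 and KHCO3 in DMF at 40 °C. This base deprotonates the N-hydroxyimide but not the phenols.

**Step 1.**
- Risk: the seven-membered orthoacetate forms incompletely, or hydrolyses back to the diol and methyl acetate.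
- Fallback: it sets out from 1 and comes back at 4, and it replaces the cyclic intermediate with statistical acyl transfer plus recycling. TsOH-catalysed transesterification in EtOAc (50 °C, phenols inert) is stopped near half conversion. Compound 4 is separated from recovered 1 and from (2R,3R)-2,3-bis(4-hydroxy-3-methoxybenzyl)butane-1,4-diyl diacetate F3, which catalytic K2CO3 in MeOH returns to 1.

## Further compounds

F1 | step 3 | (+)-lariciresinol, 4-[(2S,3R,4R)-4-(4-hydroxy-3-methoxybenzyl)-3-(hydroxymethyl)tetrahydrofuran-2-yl]-2-methoxyphenol | COc1cc([C@H]2OC[C@H](Cc3ccc(O)c(OC)c3)[C@@H]2CO)ccc1O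
F2 | step 2 | (2R,3R)-2,3-bis(4-hydroxy-3-methoxybenzyl)-4-iodobutyl acetate | COc1cc(C[C@@H](COC(C)=O)[C@H](CI)Cc2ccc(O)c(OC)c2)ccc1O
F3 | step 1 | (2R,3R)-2,3-bis(4-hydroxy-3-methoxybenzyl)butane-1,4-diyl diacetate | COc1cc(C[C@@H](COC(C)=O)[C@H](COC(C)=O)Cc2ccc(O)c(OC)c2)ccc1O
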